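**Plan**
1. Retrosynthetic cuts, in order: the three aryl O–CH2OMe helper bonds; the C2–C1′ bond between ring C and ring B (two C–H partners); the C3–O bond (via the C2=C3 epoxide); O1–C2 and C2–C3 of the pyranone (a one-carbon unit on an o-hydroxyacetophenone); the C8–CMe2 bond (aromatic Claisen of an O-prenyl ether).
2. The enabling feature is the ring-C diosphenol: the enol O3–C3=C2–H, flanked by O1 and conjugated to C4=O, is the most easily oxidised site of the chromonol and puts radical/cation character on C2, its only C–H. The anisole-type ring of MOM-protected phenol supplies the para C–H.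
3. Forward: ring A is elaborated first (O-prenylation of symmetric phloroacetophenone, Claisen to the 1,1-dimethylallyl group, bis-MOM), then ring C is closed, C3 is oxygenated, ring B is joined by anodic dehydrogenative coupling, and the MOM groups are removed.
4. Regiochemistry: the symmetry of the Claisen substrate allows only one C-allyl isomer. The OH wedged between acetyl and the tert-alkyl group stays unprotected and becomes O1, which places the side chain at C8.
5. Stereochemistry: the target has no stereocentre and no stereogenic double bond. The only stereocentres on the route (C2/C3 of the racemic cis-epoxide) are erased one step later.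

Key step: step 8

Remark: the target is achiral, so its SMILES defines a single species and no enantioselective step is required.

**Step 1**
Reactants: 1 2,4,6-trihydroxyacetophenone; 2 prenyl bromide (1-bromo-3-methylbut-2-ene)
Product: 3 1-[2,6-dihydroxy-4-(3-methylbut-2-en-1-yloxy)phenyl]ethanone
Conditions: K2CO3 (1 equiv), acetone, rt
Reagents that add atoms: none
Why: Williamson etherification; the 4-OH, para to the acetyl group, is the most acidic and the only non-chelated hydroxyl, so one equivalent of base and bromide should alkylate it on oxygen in the aprotic medium.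

**Step 2**
Reactants: 3 1-[2,6-dihydroxy-4-(3-methylbut-2-en-1-yloxy)phenyl]ethanone
Product: 4 1-[2,4,6-trihydroxy-3-(2-methylbut-3-en-2-yl)phenyl]ethanone
Conditions: PhNEt2, 185 °C, Ar, sealed tube
Reagents that add atoms: none
Why: Aromatic Claisen rearrangement ([3,3]) transfers the allyl unit with inversion to an ortho carbon to give the 1,1-dimethylallyl group; the two ortho positions are equivalent by symmetry and the para position is blocked by acetyl, so a single constitution should result after tautomerisation.

**Step 3**
Reactants: 4 1-[2,4,6-trihydroxy-3-(2-methylbut-3-en-2-yl)phenyl]ethanone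
Product: 5 1-[2-hydroxy-4,6-bis(methoxymethoxy)-3-(2-methylbut-3-en-2-yl)phenyl]ethanone
Conditions: MOMCl (2.2 equiv), iPr2NEt, CH2Cl2, 0 °C to rt
Reagents that add atoms: chloromethyl methyl ether (MOMCl), COCCl
Why: MOM etherification under amine base; the 4-OH and the unhindered 6-OH should react, while the 2-OH, wedged between acetyl and the tert-alkyl group and locked in the hydrogen bond to C=O, should stay free, which later fixes the side chain at C8.

**Step 4**
Reactants: 5 1-[2-hydroxy-4,6-bis(methoxymethoxy)-3-(2-methylbut-3-en-2-yl)phenyl]ethanone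
Product: 7 5,7-bis(methoxymethoxy)-8-(2-methylbut-3-en-2-yl)-4H-chromen-4-one, via enaminone 6 (not isolated)
Conditions: DMF-DMA, PhMe, 100 °C; then AcOH, 60 °C
Reagents that add atoms: N,N-dimethylformamide dimethyl acetal (DMF-DMA), COC(OC)N(C)C
Why: Condensation of the methyl ketone with the amide acetal gives the enaminone, and acid-promoted intramolecular oxa-Michael addition–elimination of dimethylamine (enaminone–chromone annulation) through the only free phenol should close ring C with the tert-alkyl group at C8.

**Step 5**
Reactants: 7 5,7-bis(methoxymethoxy)-8-(2-methylbut-3-en-2-yl)-4H-chromen-4-one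
Product: 8 rac-cis-2,3-epoxy-5,7-bis(methoxymethoxy)-8-(2-methylbut-3-en-2-yl)chroman-4-one
Conditions: 30% aq H2O2, aq NaOH, CH2Cl2/MeOH, 0 °C
Reagents that add atoms: hydrogen peroxide, OO
Why: Weitz–Scheffer nucleophilic epoxidation; hydroperoxide adds to C2 of the enone and the enolate closes on O–O to give the necessarily cis-fused racemic epoxide, while the isolated vinyl group is inert to the nucleophilic oxidant.

**Step 6**
Reactants: 8 rac-cis-2,3-epoxy-5,7-bis(methoxymethoxy)-8-(2-methylbut-3-en-2-yl)chroman-4-one
Product: 9 3-hydroxy-5,7-bis(methoxymethoxy)-8-(2-methylbut-3-en-2-yl)-4H-chromen-4-one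
Conditions: p-TsOH·H2O (cat.), CH2Cl2, rt
Reagents that add atoms: none
Why: Acid-catalysed epoxy ketone to diosphenol isomerisation; ionisation of the acetal-type C2–O bond (assisted by O1) and loss of the C3 proton should give the 3-hydroxychromone and remove both stereocentres, and catalytic acid without a protic nucleophile should spare the MOM acetals.

**Step 7**
Reactants: 10 phenol
Product: 11 (methoxymethoxy)benzene
Conditions: MOMCl, iPr2NEt, CH2Cl2, 0 °C to rt
Reagents that add atoms: chloromethyl methyl ether (MOMCl), COCCl
Why: Williamson-type O-alkylation of phenol; the MOM group caps the phenol against its own anodic oxidation in step 8 and leaves together with the other two in step 9.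

**Step 8**
Reactants: 9 3-hydroxy-5,7-bis(methoxymethoxy)-8-(2-methylbut-3-en-2-yl)-4H-chromen-4-one; 11 (methoxymethoxy)benzene (8 equiv)
Product: 12 3-hydroxy-5,7-bis(methoxymethoxy)-2-[4-(methoxymethoxy)phenyl]-8-(2-methylbut-3-en-2-yl)-4H-chromen-4-one
Conditions: BDD anode, Pt cathode, undivided cell, constant current (about 5 mA cm−2, about 2 F mol−1 based on 9), Bu4NPF6 (0.1 M), 2,6-lutidine (1 equiv), HFIP, 20 °C
Reagents that add atoms: none
Why: Proposed new method: anodic dehydrogenative enol–arene cross-coupling, in which the ring-C diosphenol of 9 (enol O3–C3=C2–H, hydrogen-bonded to lutidine) is the most easily oxidised site and loses e−/H+ to an α-keto-enoxyl radical with spin on C2; this radical, directly or after a second electron transfer to the O1-stabilised C2 cation, is trapped by the para carbon of the HFIP-solvated aryl ether 11, loss of e−/H+ rearomatises ring B, the 2-aryl-chroman-3,4-dione tautomerises to the flavonol, and the protons are reduced to H2 at the cathode. The closest known reaction types are the anodic phenol–arene dehydrogenative cross-coupling on boron-doped diamond in HFIP (O-protected phenols included as partners) and the oxidative coupling of 1,3-dicarbonyl enols with electron-rich arenes; C2–H arylation of a 3-hydroxy-4-pyranone in this way is not established. No ring is closed and no stereocentre is formed. The step needs cross- over homo-coupling (only 9 should be oxidised at the applied current, because 11 has a much higher potential and is present in excess as the nucleophile), para over ortho attack on 11 (steric demand of the solvated OMOM group), C2 over ring-A C6 (C6–H is deactivated by the C4 carbonyl and flanked by two OMOM groups) and an untouched vinyl group (mono-substituted, neopentylic, a poor partner for a stabilised electrophilic radical). Over-oxidation of the more electron-rich product should be limited by the MOM cap on the 4′-oxygen (no quinone-methide channel), hydrogen bonding by HFIP, the charge limit and partial conversion with recovery of 9.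

**Step 9**
Reactants: 12 3-hydroxy-5,7-bis(methoxymethoxy)-2-[4-(methoxymethoxy)phenyl]-8-(2-methylbut-3-en-2-yl)-4H-chromen-4-one
Product: 13 3,5,7-trihydroxy-2-(4-hydroxyphenyl)-8-(2-methylbut-3-en-2-yl)-4H-chromen-4-one
Conditions: HCl (1.25 M in MeOH), 40 °C
Reagents that add atoms: none
Why: Acid-catalysed transacetalisation of the three aryl MOM acetals to methanol should release the phenols as dimethoxymethane is lost, and dilute methanolic acid at 40 °C should not protonate the mono-substituted alkene next to the 7-OH.

**Compound list**
1 | 2,4,6-trihydroxyacetophenone | CC(=O)c1c(O)cc(O)cc1O | starting material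
2 | prenyl bromide (1-bromo-3-methylbut-2-ene) | CC(C)=CCBr | starting material
3 | 1-[2,6-dihydroxy-4-(3-methylbut-2-en-1-yloxy)phenyl]ethanone | CC(=O)c1c(O)cc(OCC=C(C)C)cc1O | intermediate
4 | 1-[2,4,6-trihydroxy-3-(2-methylbut-3-en-2-yl)phenyl]ethanone | CC(=O)c1c(O)cc(O)c(C(C)(C)C=C)c1O | intermediate
5 | 1-[2-hydroxy-4,6-bis(methoxymethoxy)-3-(2-methylbut-3-en-2-yl)phenyl]ethanone | CC(=O)c1c(OCOC)cc(OCOC)c(C(C)(C)C=C)c1O | intermediate
6 | (E)-3-(dimethylamino)-1-[2-hydroxy-4,6-bis(methoxymethoxy)-3-(2-methylbut-3-en-2-yl)phenyl]prop-2-en-1-one (enaminone, not isolated) | CN(C)/C=C/C(=O)c1c(OCOC)cc(OCOC)c(C(C)(C)C=C)c1O | intermediate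
7 | 5,7-bis(methoxymethoxy)-8-(2-methylbut-3-en-2-yl)-4H-chromen-4-one | C=CC(C)(C)c1c(OCOC)cc(OCOC)c2c(=O)ccoc12 | intermediate
8 | rac-cis-2,3-epoxy-5,7-bis(methoxymethoxy)-8-(2-methylbut-3-en-2-yl)chroman-4-one (racemic, one enantiomer drawn) | O=C1c2c(OCOC)cc(OCOC)c(C(C)(C)C=C)c2O[C@@H]2O[C@H]12 | intermediate
9 | 3-hydroxy-5,7-bis(methoxymethoxy)-8-(2-methylbut-3-en-2-yl)-4H-chromen-4-one | C=CC(C)(C)c1c(OCOC)cc(OCOC)c2c(=O)c(O)coc12 | intermediate
10 | phenol | Oc1ccccc1 | starting material
11 | (methoxymethoxy)benzene | COCOc1ccccc1 | intermediate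
12 | 3-hydroxy-5,7-bis(methoxymethoxy)-2-[4-(methoxymethoxy)phenyl]-8-(2-methylbut-3-en-2-yl)-4H-chromen-4-one | C=CC(C)(C)c1c(OCOC)cc(OCOC)c2c(=O)c(O)c(-c3ccc(OCOC)cc3)oc12 | intermediate
13 | 3,5,7-trihydroxy-2-(4-hydroxyphenyl)-8-(2-methylbut-3-en-2-yl)-4H-chromen-4-one | C=CC(C)(C)c1c(O)cc(O)c2c(=O)c(O)c(-c3ccc(O)cc3)oc12 | target

**Totals and risks**
Total step count: 9. Longest linear sequence: 8 (steps 1–6, 8, 9).

Steps most likely to fail:

1. Step 8 (proposed new method). The newly formed, more electron-rich flavonol may be over-oxidised at the anode. The chromonol may homo-couple through C2, the arene may be attacked ortho, and the C2 radical or cation may be captured by solvent or by the pendant vinyl group. Fallback with known chemistry: setting out from 9, electrophilic iodination of the enolate carbon C2 (I2, Na2CO3, THF/H2O, 0 °C) should give 3-hydroxy-2-iodo-5,7-bis(methoxymethoxy)-8-(2-methylbut-3-en-2-yl)-4H-chromen-4-one F1. Suzuki–Miyaura coupling of this iodide with commercial [4-(methoxymethoxy)phenyl]boronic acid (Pd(dppf)Cl2, K2CO3, dioxane/H2O, 80 °C) comes back to the route at 12.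

2. Step 2. At the rearrangement temperature the liberated o-(1,1-dimethylallyl)phenol may react further: a flanking OH may add across the vinyl group, the side chain may isomerise by an abnormal Claisen pathway, or the tert-allyl group may be lost. Fallback: setting out from 3, the rearrangement is run as a rearrangement–silylation cascade with N,O-bis(trimethylsilyl)acetamide in PhNEt2 at 185 °C, so that each phenol is masked as it forms, giving 1-[3-(2-methylbut-3-en-2-yl)-2,4,6-tris(trimethylsilyloxy)phenyl]ethanone F2. Mild methanolysis (K2CO3, MeOH, rt) then comes back to the route at 4.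

3. Step 5. Hydroperoxide or hydroxide may attack C2 and open the pyranone by retro-oxa-Michael reaction instead of closing the epoxide, and addition to the electron-rich vinylogous ester may be slow. Fallback: setting out from 5, the enaminone 6 is formed as in step 4 and cyclised with iodine (I2, pyridine, CHCl3, rt) to 3-iodo-5,7-bis(methoxymethoxy)-8-(2-methylbut-3-en-2-yl)-4H-chromen-4-one F3. Miyaura borylation (B2pin2, PdCl2(dppf), KOAc, dioxane, 80 °C) should give 5,7-bis(methoxymethoxy)-8-(2-methylbut-3-en-2-yl)-3-(4,4,5,5-tetramethyl-1,3,2-dioxaborolan-2-yl)-4H-chromen-4-one F4, and oxidation of the C–B bond (NaBO3·4H2O, THF/H2O, rt) comes back to the route at 9.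

**Further compounds**
F1 | step 8 | 3-hydroxy-2-iodo-5,7-bis(methoxymethoxy)-8-(2-methylbut-3-en-2-yl)-4H-chromen-4-one | C=CC(C)(C)c1c(OCOC)cc(OCOC)c2c(=O)c(O)c(I)oc12
F2 | step 2 | 1-[3-(2-methylbut-3-en-2-yl)-2,4,6-tris(trimethylsilyloxy)phenyl]ethanone | CC(=O)c1c(O[Si](C)(C)C)cc(O[Si](C)(C)C)c(C(C)(C)C=C)c1O[Si](C)(C)C
F3 | step 5 | 3-iodo-5,7-bis(methoxymethoxy)-8-(2-methylbut-3-en-2-yl)-4H-chromen-4-one | C=CC(C)(C)c1c(OCOC)cc(OCOC)c2c(=O)c(I)coc12
F4 | step 5 | 5,7-bis(methoxymethoxy)-8-(2-methylbut-3-en-2-yl)-3-(4,4,5,5-tetramethyl-1,3,2-dioxaborolan-2-yl)-4H-chromen-4-one | C=CC(C)(C)c1c(OCOC)cc(OCOC)c2c(=O)c(B3OC(C)(C)C(C)(C)O3)coc12
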